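**Retrosynthetic overview**

1. Target 25 ⇐ β-keto aldehyde 21: CHO → COOH, C3 ketone → 3α-OAc (hydride from the β side), desilylation.
2. Key disconnection: 21 ⇐ 3α,4α-epoxy aldehyde 20 by a stereospecific 1,2-formyl shift (C3 → C4, semipinacol) that creates the C4 quaternary centre; 20 ⇐ enal 19 ⇐ vinyl iodide 17.
3. Rings A and B ⇐ acyclic enyne–allylsilane 16 in one enantioselective gold-catalysed cation–olefin cascade (ring A closes first by C4–C5, then ring B by C9–C10; iodine is captured at C3; C5, C9, C10 are set).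
4. 16 ⇐ three-component union of enediyne 8, Me3SiCH2Cu and iodide 14 (C8–C17 and C9–C11 bonds, Z-allylsilane).
5. 8 ⇐ hexa-1,5-diyne 1; 14 ⇐ but-3-yn-1-ol 9; both E-trisubstituted alkenes come from zirconium-catalysed carboalumination.

Assumption: the SMILES is read as 3α-acetoxy-15-hydroxylabda-8(17),13E-dien-19-oic acid, (3R,4R,5R,9S,10R); labdane numbering is used for all bicyclic compounds (5α-H, 9α-H, 10β-CH3 throughout), and the ligand antipode in step 10 is the one that gives this series.

**Route**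

Step 1
Reactants: 1 hexa-1,5-diyne
Product: 3 hepta-1,5-diyne, via lithium hexa-1,5-diyn-1-ide 2 (not isolated)
Conditions: 1 (3 equiv), n-BuLi (1 equiv), THF, −78 °C; MeI, DMPU, −78 → 20 °C; fractional distillation, excess 1 recovered
Reagents that add atoms: iodomethane, IC
Why: SN2 C-methylation of a lithium acetylide; the threefold excess of the symmetrical diyne holds the reaction at the mono-methylated stage.

Step 2
Reactants: 3 hepta-1,5-diyne
Product: 6 (3E)-4-methylnon-3-en-7-yn-1-ol, via alkenyldimethylalane 4 (not isolated), via lithium alkenylbutyldimethylaluminate 5 (not isolated)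
Conditions: Me3Al (2 equiv), Cp2ZrCl2 (20 mol %), ClCH2CH2Cl, 20 °C; volatiles off; n-BuLi (1 equiv), THF–hexane, −30 °C; oxirane, −30 → 20 °C; H2O work-up
Reagents that add atoms: trimethylaluminium, C[Al](C)C; oxirane, C1CO1
Why: Negishi zirconium-catalysed syn-methylalumination adds Me and Al across the terminal alkyne only, and the derived aluminate opens oxirane with retention, which fixes the E-trisubstituted alkene.

Step 3
Reactants: 6 (3E)-4-methylnon-3-en-7-yn-1-ol
Product: 7 (6E)-9-iodo-6-methylnon-6-en-2-yne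
Conditions: I2, PPh3, imidazole, CH2Cl2, 0 °C
Reagents that add atoms: iodine, [I][I]
Why: Appel-type (Garegg–Samuelsson) iodination, an SN2 displacement of the alkoxyphosphonium ion of a primary alcohol.

Step 4
Reactants: 7 (6E)-9-iodo-6-methylnon-6-en-2-yne
Product: 8 (5E)-6-methylundec-5-ene-1,9-diyne
Conditions: LiC≡CH·H2NCH2CH2NH2, DMSO, 10 → 20 °C
Reagents that add atoms: lithium acetylide ethylenediamine complex, [Li+].[C-]#C.NCCN
Why: SN2 alkylation of lithium acetylide by the primary iodide in DMSO, where substitution outruns E2.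

Step 5
Reactants: 9 but-3-yn-1-ol
Product: 11 methyl (2E)-5-hydroxy-3-methylpent-2-enoate, via alkenylalane aluminium alkoxide 10 (not isolated)
Conditions: Me3Al (3 equiv), Cp2ZrCl2 (25 mol %), CH2Cl2, 20 °C; ClCO2Me, 0 → 20 °C; H2O work-up
Reagents that add atoms: trimethylaluminium, C[Al](C)C; methyl chloroformate, COC(=O)Cl
Why: Negishi syn-carboalumination of the alkynol (as its aluminium alkoxide) followed by C-acylation of the alkenylalane with retention gives the E-enoate, the future 13E alkene.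

Step 6
Reactants: 11 methyl (2E)-5-hydroxy-3-methylpent-2-enoate
Product: 12 methyl (2E)-5-iodo-3-methylpent-2-enoate
Conditions: I2, PPh3, imidazole, CH2Cl2, 0 °C
Reagents that add atoms: iodine, [I][I]
Why: Appel-type iodination of the primary alcohol; the enoate is inert.

Step 7
Reactants: 12 methyl (2E)-5-iodo-3-methylpent-2-enoate
Product: 13 (2E)-5-iodo-3-methylpent-2-en-1-ol
Conditions: i-Bu2AlH (2.2 equiv), CH2Cl2, −78 °C; aqueous work-up
Reagents that add atoms: none
Why: 1,2-reduction of the conjugated ester by the aluminium hydride at −78 °C leaves the primary iodide and the alkene geometry untouched.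

Step 8
Reactants: 13 (2E)-5-iodo-3-methylpent-2-en-1-ol
Product: 14 tert-butyl{[(2E)-5-iodo-3-methylpent-2-en-1-yl]oxy}diphenylsilane
Conditions: t-BuPh2SiCl, imidazole, CH2Cl2, 20 °C
Reagents that add atoms: tert-butyl(chloro)diphenylsilane, CC(C)(C)[Si](Cl)(c1ccccc1)c1ccccc1
Why: silylation of the primary allylic alcohol gives an ether that survives organocopper, organolithium, base, BF3 and hydride steps.

Step 9
Reactants: 8 (5E)-6-methylundec-5-ene-1,9-diyne; 14 tert-butyl{[(2E)-5-iodo-3-methylpent-2-en-1-yl]oxy}diphenylsilane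
Product: 16 tert-butyl{[(2E,6Z,10E)-3,11-dimethyl-7-[(trimethylsilyl)methyl]hexadeca-2,6,10-trien-14-yn-1-yl]oxy}diphenylsilane, via alkenylcopper 15 (not isolated)
Conditions: Me3SiCH2MgCl, CuBr·SMe2, Et2O–Me2S, −40 °C; 8, −25 → 0 °C; 14, P(OEt)3, DMPU, THF, −20 → 20 °C
Reagents that add atoms: (trimethylsilyl)methylmagnesium chloride, C[Si](C)(C)C[Mg]Cl
Why: Normant syn-carbocupration of the terminal alkyne puts CH2SiMe3 on the inner carbon cis to copper, and SN2 alkylation of the alkenylcopper by the primary iodide goes with retention, so the allylsilane forms as the single 6Z isomer.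

Step 10
Reactants: 16 tert-butyl{[(2E,6Z,10E)-3,11-dimethyl-7-[(trimethylsilyl)methyl]hexadeca-2,6,10-trien-14-yn-1-yl]oxy}diphenylsilane
Product: 17 tert-butyl[(3-iodo-19-norlabda-3,8(17),13E-trien-15-yl)oxy]diphenylsilane
Conditions: [DTBM-SEGPHOS](AuCl)2 (5 mol %, whichever enantiomer leads to 17) premixed with AgSbF6 (10 mol %) and filtered from AgCl; N-iodosuccinimide (1.1 equiv), 4 Å MS, CH2Cl2–toluene, −40 °C
Reagents that add atoms: N-iodosuccinimide, O=C1CCC(=O)N1I
Why: Proposed new method: the cationic digold bisphosphine complex binds the internal alkyne (monovalent gold is alkynophilic and ignores the alkenes), the C5=C10 alkene attacks C4 anti to gold (6-endo-dig) and the C10 cation is trapped at once by allylsilane carbon C9 through a chair–chair transition state (trans ring fusion, equatorial side chain), loss of Me3Si+ gives only the exocyclic C8(17) alkene, and N-iodosuccinimide iodinates the C3–Au bond with retention while succinimide takes up the silyl group and frees the catalyst, so the chiral pocket fixes C5, C9 and C10 in one operation; the closest known reactions are the enantioselective gold-catalysed alkyne-initiated polyene cyclisation ended by protodeauration, the iododeauration of vinylgold species by N-iodosuccinimide and the allylsilane-terminated cation–olefin cyclisation, which have not been combined nor shown with an internal alkyne.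

Step 11
Reactants: 17 tert-butyl[(3-iodo-19-norlabda-3,8(17),13E-trien-15-yl)oxy]diphenylsilane
Product: 19 tert-butyldiphenylsilyl ether of 15-hydroxy-19(4→3)-abeo-labda-3,8(17),13E-trien-19-al, via vinyllithium 18 (not isolated)
Conditions: t-BuLi (2.1 equiv), THF, −78 °C; DMF, −78 → 0 °C; H2O work-up
Reagents that add atoms: N,N-dimethylformamide, CN(C)C=O
Why: iodine–lithium exchange and formylation of the vinyllithium with DMF (Bouveault-type) give the tetrasubstituted ring-A enal (CHO on C3, CH3 on C4).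

Step 12
Reactants: 19 tert-butyldiphenylsilyl ether of 15-hydroxy-19(4→3)-abeo-labda-3,8(17),13E-trien-19-al
Product: 20 tert-butyldiphenylsilyl ether of 3α,4α-epoxy-15-hydroxy-19(4→3)-abeo-labda-8(17),13E-dien-19-al
Conditions: 30% H2O2, NaOH (0.3 equiv), MeOH–THF, 0 °C
Reagents that add atoms: hydrogen peroxide, OO
Why: Weitz–Scheffer nucleophilic epoxidation touches only the electron-poor enal alkene, and hydroperoxide adds to C4 from the α face, anti to the axial C10 methyl, so the 3α,4α-epoxide forms (C3 and C4 set).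

Step 13
Reactants: 20 tert-butyldiphenylsilyl ether of 3α,4α-epoxy-15-hydroxy-19(4→3)-abeo-labda-8(17),13E-dien-19-al
Product: 21 tert-butyldiphenylsilyl ether of 15-hydroxy-3-oxolabda-8(17),13E-dien-19-al
Conditions: BF3·OEt2 (0.5 equiv), CH2Cl2, −78 → −30 °C
Reagents that add atoms: none
Why: Lewis-acid semipinacol (Meinwald-type) rearrangement of an α,β-epoxy aldehyde to a β-keto aldehyde: the epoxide opens at tertiary C4 and the formyl group shifts from C3 to C4 anti to the leaving oxygen, that is on the β face, which sets the C4 quaternary centre (axial CHO, equatorial CH3).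

Step 14
Reactants: 21 tert-butyldiphenylsilyl ether of 15-hydroxy-3-oxolabda-8(17),13E-dien-19-al
Product: 22 tert-butyldiphenylsilyl ether of 15-hydroxy-3-oxolabda-8(17),13E-dien-19-oic acid
Conditions: NaClO2, NaH2PO4, 2-methylbut-2-ene (20 equiv), t-BuOH–H2O, 0 °C; cold extractive work-up, used at once
Reagents that add atoms: sodium chlorite, [Na+].[O-]Cl=O
Why: Pinnick (Lindgren–Kraus) oxidation converts the hindered, non-enolisable aldehyde into the acid without touching the ketone or, with the alkene scavenger, the C=C bonds.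

Step 15
Reactants: 22 tert-butyldiphenylsilyl ether of 15-hydroxy-3-oxolabda-8(17),13E-dien-19-oic acid
Product: 24 tert-butyldiphenylsilyl ether of 3α-acetoxy-15-hydroxylabda-8(17),13E-dien-19-oic acid, via dilithium alkoxide carboxylate 23 (not isolated)
Conditions: LiBH(s-Bu)3 (2.4 equiv), THF, −78 °C; Ac2O (1.5 equiv), DMAP, −78 → 0 °C; H2O work-up (pH 4)
Reagents that add atoms: acetic anhydride, CC(=O)OC(C)=O
Why: the first hydride equivalent only makes the carboxylate (which does not decarboxylate), the bulky borohydride then attacks the C3 ketone on the equatorial β trajectory to give the axial 3α-alkoxide (sets C3), and this alkoxide is O-acetylated in the same flask.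

Step 16
Reactants: 24 tert-butyldiphenylsilyl ether of 3α-acetoxy-15-hydroxylabda-8(17),13E-dien-19-oic acid
Product: 25 (3R,4R,5R,9S,10R)-3-acetoxy-15-hydroxylabda-8(17),13E-dien-19-oic acid
Conditions: Bu4NF, AcOH (1:1), THF, 20 °C
Reagents that add atoms: none
Why: buffered fluoride cleaves the primary silyl ether; the hindered axial acetate and the exocyclic alkene are stable.

**Compound list**

1 | hexa-1,5-diyne | C#CCCC#C | starting material
2 | lithium hexa-1,5-diyn-1-ide (not isolated) | [Li+].[C-]#CCCC#C | intermediate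
3 | hepta-1,5-diyne | CC#CCCC#C | intermediate
4 | [(1E)-2-methylhept-1-en-5-yn-1-yl]dimethylalane (not isolated) | CC#CCC/C(C)=C/[Al](C)C | intermediate
5 | lithium butyl(dimethyl)[(1E)-2-methylhept-1-en-5-yn-1-yl]aluminate (not isolated) | CC#CCC/C(C)=C/[Al-](C)(C)CCCC.[Li+] | intermediate
6 | (3E)-4-methylnon-3-en-7-yn-1-ol | CC#CCC/C(C)=C/CCO | intermediate
7 | (6E)-9-iodo-6-methylnon-6-en-2-yne | CC#CCC/C(C)=C/CCI | intermediate
8 | (5E)-6-methylundec-5-ene-1,9-diyne | CC#CCC/C(C)=C/CCC#C | intermediate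
9 | but-3-yn-1-ol | C#CCCO | starting material
10 | {[(3E)-4-(dimethylalumanyl)-3-methylbut-3-en-1-yl]oxy}dimethylalane (not isolated) | C[Al](C)OCC/C(C)=C/[Al](C)C | intermediate
11 | methyl (2E)-5-hydroxy-3-methylpent-2-enoate | OCC/C(C)=C/C(=O)OC | intermediate
12 | methyl (2E)-5-iodo-3-methylpent-2-enoate | ICC/C(C)=C/C(=O)OC | intermediate
13 | (2E)-5-iodo-3-methylpent-2-en-1-ol | ICC/C(C)=C/CO | intermediate
14 | tert-butyl{[(2E)-5-iodo-3-methylpent-2-en-1-yl]oxy}diphenylsilane | ICC/C(C)=C/CO[Si](c1ccccc1)(c1ccccc1)C(C)(C)C | intermediate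
15 | [(1Z,5E)-6-methyl-2-[(trimethylsilyl)methyl]undeca-1,5-dien-9-yn-1-yl]copper (not isolated) | CC#CCC/C(C)=C/CC/C(C[Si](C)(C)C)=C/[Cu] | intermediate
16 | tert-butyl{[(2E,6Z,10E)-3,11-dimethyl-7-[(trimethylsilyl)methyl]hexadeca-2,6,10-trien-14-yn-1-yl]oxy}diphenylsilane | CC#CCC/C(C)=C/CC/C(C[Si](C)(C)C)=C/CC/C(C)=C/CO[Si](c1ccccc1)(c1ccccc1)C(C)(C)C | intermediate
17 | tert-butyl[(3-iodo-19-norlabda-3,8(17),13E-trien-15-yl)oxy]diphenylsilane (5α-H, 9α-H, 10β-CH3) | C=C1CC[C@@H]2[C@](C)(CCC(=C2C)I)[C@H]1CC/C(C)=C/CO[Si](c1ccccc1)(c1ccccc1)C(C)(C)C | intermediate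
18 | 3-lithio analogue of 17 (not isolated) | C=C1CC[C@@H]2[C@](C)(CCC([Li])=C2C)[C@H]1CC/C(C)=C/CO[Si](c1ccccc1)(c1ccccc1)C(C)(C)C | intermediate
19 | tert-butyldiphenylsilyl ether of 15-hydroxy-19(4→3)-abeo-labda-3,8(17),13E-trien-19-al (CHO on C3, CH3 on C4) | C=C1CC[C@@H]2[C@](C)(CCC(C=O)=C2C)[C@H]1CC/C(C)=C/CO[Si](c1ccccc1)(c1ccccc1)C(C)(C)C | intermediate
20 | tert-butyldiphenylsilyl ether of 3α,4α-epoxy-15-hydroxy-19(4→3)-abeo-labda-8(17),13E-dien-19-al | C=C1CC[C@@H]2[C@](C)(CC[C@@]3(C=O)O[C@@]23C)[C@H]1CC/C(C)=C/CO[Si](c1ccccc1)(c1ccccc1)C(C)(C)C | intermediate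
21 | tert-butyldiphenylsilyl ether of 15-hydroxy-3-oxolabda-8(17),13E-dien-19-al (4β-CHO, 4α-CH3) | C=C1CC[C@@H]2[C@](C)(CCC(=O)[C@]2(C)C=O)[C@H]1CC/C(C)=C/CO[Si](c1ccccc1)(c1ccccc1)C(C)(C)C | intermediate
22 | tert-butyldiphenylsilyl ether of 15-hydroxy-3-oxolabda-8(17),13E-dien-19-oic acid | C=C1CC[C@@H]2[C@](C)(CCC(=O)[C@]2(C)C(=O)O)[C@H]1CC/C(C)=C/CO[Si](c1ccccc1)(c1ccccc1)C(C)(C)C | intermediate
23 | dilithium 15-[(tert-butyldiphenylsilyl)oxy]-3α-oxidolabda-8(17),13E-dien-19-oate (not isolated) | [Li+].[Li+].C=C1CC[C@@H]2[C@](C)(CC[C@@H]([O-])[C@]2(C)C(=O)[O-])[C@H]1CC/C(C)=C/CO[Si](c1ccccc1)(c1ccccc1)C(C)(C)C | intermediate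
24 | tert-butyldiphenylsilyl ether of 3α-acetoxy-15-hydroxylabda-8(17),13E-dien-19-oic acid | C=C1CC[C@@H]2[C@](C)(CC[C@@H](OC(C)=O)[C@]2(C)C(=O)O)[C@H]1CC/C(C)=C/CO[Si](c1ccccc1)(c1ccccc1)C(C)(C)C | intermediate
25 | (3R,4R,5R,9S,10R)-3-acetoxy-15-hydroxylabda-8(17),13E-dien-19-oic acid | C=C1CC[C@@H]2[C@](C)(CC[C@@H](OC(C)=O)[C@]2(C)C(=O)O)[C@H]1CC/C(C)=C/CO | target

**Step count and risks**

Total step count: 16. Longest linear sequence: 12 (steps 1–4 and 9–16; the branch 5–8 and 9–16 is equally long).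

The three steps most likely to fail:

Step 10 (the proposed new cascade). Risks: N-iodosuccinimide may attack the allylsilane or an alkene before the gold cycle turns over, the ee may be low with an internal alkyne, and the C13 alkene may close a third ring. The fallback uses known chemistry, sets out from 16 and comes back at 19. Compound 16 is cyclised with the same chiral digold catalyst but with methanol (2 equiv) in place of N-iodosuccinimide, which is the established proton-terminated mode of enantioselective gold-catalysed enyne polycyclisation, to give tert-butyl[(19-norlabda-3,8(17),13E-trien-15-yl)oxy]diphenylsilane F1. The trisubstituted ring-A alkene of F1, the most electron-rich one, is epoxidised with mCPBA (1.0 equiv, NaHCO3, CH2Cl2, −40 °C) from the α face to tert-butyl[(3α,4α-epoxy-19-norlabda-8(17),13E-dien-15-yl)oxy]diphenylsilane F2. An InCl3-catalysed Meinwald rearrangement (1,2-hydride shift) gives the ketone 15-[(tert-butyldiphenylsilyl)oxy]-19-norlabda-8(17),13E-dien-3-one F3. Tf2O with 2,6-di-tert-butyl-4-methylpyridine gives the more substituted enol triflate 15-[(tert-butyldiphenylsilyl)oxy]-19-norlabda-3,8(17),13E-trien-3-yl trifluoromethanesulfonate F4. Formylation with Pd(PPh3)4 (zerovalent palladium), CO and Bu3SnH then gives enal 19, and the route continues at step 12.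

Step 9 (three-component carbocupration and alkylation). Risks: the α-silyl copper reagent may add slowly, and the alkenylcopper may be alkylated poorly by an unactivated primary iodide. The fallback sets out from 15 and 14 and comes back at 16. Alkenylcopper 15 is quenched with I2 at −40 °C to give (1Z,5E)-1-iodo-6-methyl-2-[(trimethylsilyl)methyl]undeca-1,5-dien-9-yne F5. Iodide 14 is converted with zinc dust and LiCl in THF into {(3E)-5-[(tert-butyldiphenylsilyl)oxy]-3-methylpent-3-en-1-yl}zinc iodide F6. A Negishi cross-coupling of F5 and F6 with Pd(PPh3)4 (zerovalent palladium), which retains the alkene geometry, gives 16.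

Step 14 (oxidation to the β-keto acid). Risks: acid 22 may lose CO2 before it is reduced, and hypochlorite may attack the alkenes. The fallback sets out from 21 and comes back at 24. Both carbonyl groups of 21 are reduced with LiBH(s-Bu)3 (THF, −78 °C) to 15-[(tert-butyldiphenylsilyl)oxy]labda-8(17),13E-diene-3α,19-diol F7. TEMPO with PhI(OAc)2 oxidises only the primary alcohol to 15-[(tert-butyldiphenylsilyl)oxy]-3α-hydroxylabda-8(17),13E-dien-19-al F8. Pinnick oxidation gives 15-[(tert-butyldiphenylsilyl)oxy]-3α-hydroxylabda-8(17),13E-dien-19-oic acid F9, which is not a β-keto acid. Acetylation (Ac2O, pyridine, DMAP) gives 24.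

**Further compounds**

F1 | step 10 | tert-butyl[(19-norlabda-3,8(17),13E-trien-15-yl)oxy]diphenylsilane | C=C1CC[C@@H]2[C@](C)(CCC=C2C)[C@H]1CC/C(C)=C/CO[Si](c1ccccc1)(c1ccccc1)C(C)(C)C
F2 | step 10 | tert-butyl[(3α,4α-epoxy-19-norlabda-8(17),13E-dien-15-yl)oxy]diphenylsilane | C=C1CC[C@@H]2[C@](C)(CC[C@H]3O[C@@]23C)[C@H]1CC/C(C)=C/CO[Si](c1ccccc1)(c1ccccc1)C(C)(C)C
F3 | step 10 | 15-[(tert-butyldiphenylsilyl)oxy]-19-norlabda-8(17),13E-dien-3-one (4α-methyl) | C=C1CC[C@@H]2[C@](C)(CCC(=O)[C@H]2C)[C@H]1CC/C(C)=C/CO[Si](c1ccccc1)(c1ccccc1)C(C)(C)C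
F4 | step 10 | 15-[(tert-butyldiphenylsilyl)oxy]-19-norlabda-3,8(17),13E-trien-3-yl trifluoromethanesulfonate | C=C1CC[C@@H]2[C@](C)(CCC(OS(=O)(=O)C(F)(F)F)=C2C)[C@H]1CC/C(C)=C/CO[Si](c1ccccc1)(c1ccccc1)C(C)(C)C
F5 | step 9 | (1Z,5E)-1-iodo-6-methyl-2-[(trimethylsilyl)methyl]undeca-1,5-dien-9-yne | CC#CCC/C(C)=C/CC/C(C[Si](C)(C)C)=C/I
F6 | step 9 | {(3E)-5-[(tert-butyldiphenylsilyl)oxy]-3-methylpent-3-en-1-yl}zinc iodide | I[Zn]CC/C(C)=C/CO[Si](c1ccccc1)(c1ccccc1)C(C)(C)C
F7 | step 14 | 15-[(tert-butyldiphenylsilyl)oxy]labda-8(17),13E-diene-3α,19-diol | C=C1CC[C@@H]2[C@](C)(CC[C@@H](O)[C@]2(C)CO)[C@H]1CC/C(C)=C/CO[Si](c1ccccc1)(c1ccccc1)C(C)(C)C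
F8 | step 14 | 15-[(tert-butyldiphenylsilyl)oxy]-3α-hydroxylabda-8(17),13E-dien-19-al | C=C1CC[C@@H]2[C@](C)(CC[C@@H](O)[C@]2(C)C=O)[C@H]1CC/C(C)=C/CO[Si](c1ccccc1)(c1ccccc1)C(C)(C)C
F9 | step 14 | 15-[(tert-butyldiphenylsilyl)oxy]-3α-hydroxylabda-8(17),13E-dien-19-oic acid | C=C1CC[C@@H]2[C@](C)(CC[C@@H](O)[C@]2(C)C(=O)O)[C@H]1CC/C(C)=C/CO[Si](c1ccccc1)(c1ccccc1)C(C)(C)C
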